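| setting | eta | zeta | gamma | red | amber |
|---|---|---|---|---|---|
| E | 0.050 M (fed, over 12 min) | 0.050 M (fed, over 12 min) | 0.050 M (fed, over 12 min) | 0.050 M (fed, over 12 min) | 0.050 M |
| L | 0.025 M | 0.025 M | 0.052 M | 0.0250 M | 0.100 M |
| Z | 4 µM | 6.2 µM | 4.6 µM | 4.6 µM | 10 µM |
| remark | run made earlier; the fed solution adds 1.0 times the starting volume | run made earlier; the fed solution adds 1.0 times the starting volume | run made earlier; the fed solution adds 1.0 times the starting volume | the fed solution adds 1.0 times the starting volume | everything together at the start, the whole solution of E included, so that from the start the volume is larger by 1.0 times the starting volume |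
| time |  |  |  | 40 min | 40 min |

- eta (time / min: X / %, E / %): 1.00: 0.7, 5.2; 3.00: 4.9, 13.7; 6.00: 10.5, 23.3; 8.00: 9.3, 32.6; 12.0: 11.6, 55.3; 15.0: 12.2, 53.3; 20.0: 12.2, 50.3
- zeta (time / min: X / %, E / %): 3.00: 7.0, 12.1; 6.00: 10.5, 21.7; 8.00: 14.7, 31.9; 12.0: 14.1, 56.9; 15.0: 15.3, 52.3; 20.0: 17.9, 49.6
- gamma (time / min: X / %, E / %): 4.00: 13.1, 8.0; 8.00: 19.9, 16.8; 12.0: 26.0, 26.9; 15.0: 28.5, 17.7; 20.0: 29.6, 11.5

(standard deviation of a reading: 1 percentage point)

- which one finishes higher in amount of X, in percent of the E charged ("neither" within 2 percentage points) (red / amber / neither)
- amount of X at the end, in percent of the E charged, red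
- amount of X at the end, in percent of the E charged, amber

- amounts are per litre of the starting volume; all of the dose is in the solution fed
- the numbers in the tables scatter with a standard deviation of 1 percentage point
- percentages count the whole charge, also what has not yet gone in

1. Run eta stops with E near 50.3%, and its L charge equals 50.0% of the E charge, so L is the limiting reagent, taken one for one with E, and red is an L-short flask as well. In eta the feed has delivered 50.0% of the E at 6.00 min, and 23.3% stands unused. Thus 26.7% is spent, which is half of the L.

2. Dividing that half-time by ln(2) gives 8.66 min. This is the working life of L: the time L would last at its early pace. The rule is that final X equals early X rate times working life, with X rate following L.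

3. First way to red: between eta and zeta, the plateaus 12.2% and 17.9% interpolate at red's Z to 13.8%.

4. Second way: gamma has red's Z and makes 13.1% in 4.00 min. Scaled to red's L, that rate becomes 0.0157 min⁻¹ of the charge. Times the working life, it gives 13.6%. The two ways use different readings and agree, so about 13.6% stands for red.

5. Amber: scaling gamma's rate for Z, L and volume gives 0.0799 min⁻¹. Here E ends the run, not L. Gamma's fall of E after its feed, scaled to amber's charged L, gives an E half-life of 0.757 min with L held at that charge. Amber reaches the E concentration of gamma's first reading after 3.06 such half-lives, which is 2.32 min counted at charged L. L falls on the way, so this count is not clock time. In this reckoning the X rate and the loss of E both follow L, so that fall cancels in their ratio, and X is still the rate at charged L times the counted time. That gives 18.5% down to that E, more than red.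

6. The forecast says amber, with 14% for red and 26% for amber, higher than this reckoning for amber, on the grounds that “Amber is a batch with excess L”.

7. The flasks give amber as the higher one, with 13.9% for red and 28.6% for amber.

    L + G ⇌ J (K = 11.0 L mol⁻¹, k = 1.10 × 10⁵ L mol⁻¹ s⁻¹)
    E + L → Q (k = 0.280 L mol⁻¹ s⁻¹)
    2 G ⇌ D, settled at all times (K = 3.30 × 10⁶ L mol⁻¹)
    J → Z + X (k = 160 s⁻¹)
    E + Z ⇌ G (K = 45.0 L mol⁻¹, k = 1.70 × 10⁵ L mol⁻¹ s⁻¹)

In red at 6.31 min, E + L to Q takes L at 0.047 of the forward rate of L + G to J, while J falls back 62 times faster than it goes on to X. Counting that return, Q takes L 2.97 times as fast as the path to X. Red's result, with L down to 0.00911%, corresponds to a working life of 8.85 min against the reckoned 8.66 min. Amber's result, divided by its rate at charged L, corresponds to 3.58 min against the 2.32 min counted at charged L down to the E of gamma's first reading.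

The readings stem from a simulated flask with constants of no real substance; noise was put on by code.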